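The two C6–O ester bonds are cut first (they are formed with inversion), which gives (2E,6E)-2,6-dimethylocta-2,6-dienedioic acid and two copies of the 6-epi amino alcohol. In that alcohol the C6–C7 bond of the cyclopentane ring is cut, and the resulting vinyl/CH2CHO pair is traced back to a δ-lactone fused to a pyridine.
Enabling feature: in each octahydrocyclopenta[c]pyridine unit the oxygen sits on C6, and the neighbouring C7 carries a methyl group and is bonded to the ring-fusion carbon C7a. C6 can therefore start as the aldehyde carbon of a C4a–CH2CHO arm, and C7 with its methyl as the inner and terminal carbons of a vinyl group on C7a.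
Ring order: pyridine ring (bought), temporary fused lactone ring, piperidine ring by hydrogenation, lactone opened to vinyl and hydroxyethyl, cyclopentane ring closed last with SmI2. The C10 chain from geranyl acetate is attached at the very end.
Stereochemistry: C4, C4a and C7a arise all-cis from syn hydrogenation of the pyridinium salt and are made absolute by a salt resolution directly afterwards. C7 and C6 are set in the radical closure under control of these centres, C6 is inverted in the Mitsunobu step, and both E alkenes come from the geranyl skeleton and an E-selective allylic oxidation.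
Key step: step 9

Assumption: the enantiomer of acid 10 is chosen so that, of the two diastereomeric salts it forms with 9, the one holding the (4aS,5R,8aS)-lactone is the less soluble; the configuration is checked by X-ray analysis of the salt.

Step 1
Reactants: 1 3-bromo-4,5-dimethylpyridine; 2 paraformaldehyde (source of formaldehyde)
Product: 4 2-(3-bromo-5-methylpyridin-4-yl)ethan-1-ol, via 4-lithiomethylpyridine 3 (not isolated)
Conditions: LDA, THF, −78 °C; (CH2O)n, −78 °C → rt; H2O
Reagents that add atoms: formaldehyde from paraformaldehyde 2, C=O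
Why: Lateral lithiation, in which LDA deprotonates only the 4-methyl group because its anion is delocalised onto the ring nitrogen (the 5-methyl group cannot do this), and the picolyllithium adds to formaldehyde while the C–Br bond stays intact at low temperature.

Step 2
Reactants: 4 2-(3-bromo-5-methylpyridin-4-yl)ethan-1-ol; 5 carbon monoxide
Product: 6 5-methyl-3,4-dihydro-1H-pyrano[3,4-c]pyridin-1-one
Conditions: CO (3 bar), Pd(OAc)2 (cat.), dppf (cat.), Et3N, DMF, 100 °C
Reagents that add atoms: carbon monoxide 5, [C-]#[O+]
Why: Palladium-catalysed carbonylative lactonisation (intramolecular alkoxycarbonylation of a heteroaryl bromide), in which oxidative addition, CO insertion and capture of the acylpalladium by the tethered primary alcohol close the six-membered lactone whose carbonyl carbon is the future C7.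

Step 3
Reactants: 6 5-methyl-3,4-dihydro-1H-pyrano[3,4-c]pyridin-1-one; 7 iodomethane
Product: 8 5,7-dimethyl-1-oxo-3,4-dihydro-1H-pyrano[3,4-c]pyridin-7-ium iodide
Conditions: MeI, MeCN, 50 °C (sealed)
Reagents that add atoms: iodomethane 7, CI
Why: Menshutkin N-alkylation of the unhindered pyridine nitrogen installs the N-methyl group of the target and activates the ring for hydrogenation.

Step 4
Reactants: 8 5,7-dimethyl-1-oxo-3,4-dihydro-1H-pyrano[3,4-c]pyridin-7-ium iodide
Product: 9 rac-(4aS,5R,8aS)-5,7-dimethyloctahydro-1H-pyrano[3,4-c]pyridin-1-one (all-cis: H4a, H5 and H8a on one face)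
Conditions: H2 (5 bar), PtO2 (cat.), AcOH, rt; cold aq. K2CO3
Reagents that add atoms: none
Why: Heterogeneous hydrogenation of a pyridinium salt delivers all hydrogen atoms from the face bound to platinum, so H4a, H5 and H8a should end on one side (all-cis, racemic), and the lactone survives because it has no benzylic C–O bond.

Step 5
Reactants: 9 rac-(4aS,5R,8aS)-5,7-dimethyloctahydro-1H-pyrano[3,4-c]pyridin-1-one; 10 O,O'-di-p-toluoyltartaric acid of the handedness that crystallises with the (4aS,5R,8aS)-lactone
Product: 11 (4aS,5R,8aS)-5,7-dimethyl-1-oxooctahydro-1H-pyrano[3,4-c]pyridin-7-ium hydrogen di-p-toluoyltartrate (1:1 salt)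
Conditions: 10 (0.5 equiv), i-PrOH/acetone, reflux → rt; recrystallisation
Reagents that add atoms: O,O'-di-p-toluoyltartaric acid 10, OC(=O)C(OC(=O)c1ccc(C)cc1)C(OC(=O)c1ccc(C)cc1)C(=O)O
Why: Classical resolution through diastereomeric salts, in which the tertiary amine pairs with the enantiopure acid, half an equivalent of acid leaves the unwanted enantiomer in solution as free base, and the crystalline salt fixes the absolute configuration at C4a, C5 and C8a.

Step 6
Reactants: 11 lactone hydrogen di-p-toluoyltartrate salt
Product: 13 (4aS,5R,8aS)-5,7-dimethyloctahydro-1H-pyrano[3,4-c]pyridin-1-ol (lactol; anomer mixture), via free lactone base 12 (not isolated)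
Conditions: cold aq. K2CO3/CH2Cl2, dry; DIBAL-H, CH2Cl2, −78 °C; aq. Rochelle salt
Reagents that add atoms: none
Why: Partial reduction of a lactone with DIBAL-H, in which the tetrahedral aluminium hemiacetal formed from the liberated base is stable at −78 °C and collapses only on work-up, so reduction stops at the lactol and the α-stereocentre C8a is untouched.

Step 7
Reactants: 13 (4aS,5R,8aS)-5,7-dimethyloctahydro-1H-pyrano[3,4-c]pyridin-1-ol; 14 methyltriphenylphosphonium bromide
Product: 16 2-[(3S,4S,5R)-3-ethenyl-1,5-dimethylpiperidin-4-yl]ethan-1-ol, via methylidenetriphenylphosphorane 15 (not isolated)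
Conditions: 14, KOt-Bu, THF, 0 °C; then 13, 0 °C → rt
Reagents that add atoms: methyltriphenylphosphonium bromide 14, C[P+](c1ccccc1)(c1ccccc1)c1ccccc1.[Br-]
Why: Wittig methylenation of a lactol through its open hydroxy aldehyde form turns the former lactone carbonyl carbon into the inner vinyl carbon and frees the 2-hydroxyethyl arm in the same operation, the fast reaction of the unstabilised ylide being expected to outrun enolisation at C3.

Step 8
Reactants: 16 2-[(3S,4S,5R)-3-ethenyl-1,5-dimethylpiperidin-4-yl]ethan-1-ol
Product: 17 2-[(3S,4S,5R)-3-ethenyl-1,5-dimethylpiperidin-4-yl]acetaldehyde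
Conditions: (COCl)2, DMSO, CH2Cl2, −78 °C; Et3N, −78 → 0 °C
Reagents that add atoms: none
Why: Swern oxidation stops at the aldehyde, tolerates the tertiary amine and the alkene, and cannot epimerise anything because the carbon α to the new carbonyl group is a CH2 group.

Step 9
Reactants: 17 2-[(3S,4S,5R)-3-ethenyl-1,5-dimethylpiperidin-4-yl]acetaldehyde
Product: 21 (4R,4aS,6S,7S,7aR)-2,4,7-trimethyloctahydro-1H-cyclopenta[c]pyridin-6-ol (6-epi amino alcohol), via samarium ketyl 18 (not isolated), via cyclised primary radical 19 (not isolated), via alkylsamarium alkoxide 20 (not isolated)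
Conditions: SmI2 (3 equiv), HMPA, t-BuOH, THF, 0 °C → rt, slow addition of 17, high dilution
Reagents that add atoms: none
Why: SmI2–HMPA transfers one electron to the aldehyde to give ketyl 18, whose now nucleophilic C6 radical adds to the inner vinyl carbon C7, after which primary radical 19 is reduced by a second SmI2 to alkylsamarium 20 and protonated by t-BuOH, so the terminal vinyl carbon ends as the 7-methyl group. The closest known reaction type is the SmI2/HMPA-mediated reductive ketyl–olefin cyclisation of δ,ε-unsaturated aldehydes and ketones that carry unactivated alkenes. The cyclopentane ring closes in the 5-exo-trig mode through a chair-like transition state, and the cis ring fusion is fixed beforehand because the axial CH2CHO arm on C4a and the equatorial vinyl group on C7a are gauche neighbours on the same face of the piperidine chair. C7 is controlled by the vinyl rotamer in which the C7a–H bond eclipses the C=C bond (least allylic strain), so attack from the C4a side leaves the CH2 terminus on the convex face, syn to H7a and trans to C1. C6 is controlled by electrostatic and steric repulsion between the samarium-bound ketyl oxygen and the alkene, which sets the C–O bond anti to the C7=CH2 bond and should give hydroxyl trans to methyl, the 6S alcohol. The step needs cyclisation to beat simple reduction and pinacol coupling and 5-exo to beat 6-endo closure, which the preorganised all-cis piperidine, slow addition to excess reductant at high dilution and the weak proton donor t-BuOH should secure.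

Step 10
Reactants: 22 geranyl acetate
Product: 23 (2E,6E)-8-hydroxy-3,7-dimethylocta-2,6-dien-1-yl acetate
Conditions: SeO2 (cat.), t-BuOOH, CH2Cl2, 0 °C → rt
Reagents that add atoms: tert-butyl hydroperoxide, CC(C)(C)OO; selenium dioxide (catalytic oxygen carrier), O=[Se]=O
Why: Riley allylic oxidation (ene reaction followed by [2,3]-sigmatropic shift) attacks the electron-richer 6,7-alkene, the 2,3-alkene being deactivated by the allylic acetate, and its cyclic transition state places the new hydroxyl on the E methyl group.

Step 11
Reactants: 23 (2E,6E)-8-hydroxy-3,7-dimethylocta-2,6-dien-1-yl acetate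
Product: 24 (2E,6E)-2,6-dimethylocta-2,6-diene-1,8-diol
Conditions: K2CO3 (cat.), MeOH, rt
Reagents that add atoms: none
Why: Base-catalysed transesterification with methanol removes the acetate without affecting either alkene.

Step 12
Reactants: 24 (2E,6E)-2,6-dimethylocta-2,6-diene-1,8-diol
Product: 25 (2E,6E)-2,6-dimethylocta-2,6-dienedial
Conditions: MnO2 (excess), CH2Cl2, rt
Reagents that add atoms: none
Why: Manganese dioxide oxidation is selective for allylic alcohols, stops at the enal and runs under neutral conditions that should keep both double bonds E.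

Step 13
Reactants: 25 (2E,6E)-2,6-dimethylocta-2,6-dienedial
Product: 26 (2E,6E)-2,6-dimethylocta-2,6-dienedioic acid
Conditions: NaClO2, NaH2PO4, 2-methylbut-2-ene, t-BuOH/H2O, rt
Reagents that add atoms: sodium chlorite, [Na+].[O-]Cl=O
Why: Pinnick oxidation converts both enals into the acids under buffered conditions without conjugate addition or E/Z isomerisation, the alkene scavenger removing hypochlorous acid.

Step 14
Reactants: 21 (4R,4aS,6S,7S,7aR)-2,4,7-trimethyloctahydro-1H-cyclopenta[c]pyridin-6-ol (2.1 equiv); 26 (2E,6E)-2,6-dimethylocta-2,6-dienedioic acid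
Product: 29 bis[(4R,4aS,6R,7S,7aR)-2,4,7-trimethyloctahydro-1H-cyclopenta[c]pyridin-6-yl] (2E,6E)-2,6-dimethylocta-2,6-dienedioate (target), via C8 monoester 27 (not isolated), via C1 monoester 28 (not isolated)
Conditions: PPh3, DIAD, THF, 0 °C → rt
Reagents that add atoms: none
Why: Twofold Mitsunobu esterification, in which each alkoxyphosphonium ion formed from the concave 6S hydroxyl group is displaced by a carboxylate of 26 from the open convex face in an SN2 process, inverting C6 to 6R in both halves and leaving the conjugated E alkenes untouched.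

Compound list
1 | 3-bromo-4,5-dimethylpyridine | Cc1cncc(Br)c1C | starting material
2 | paraformaldehyde (reacts as formaldehyde) | C=O | starting material
3 | (3-bromo-5-methylpyridin-4-yl)methyllithium | [Li]Cc1c(C)cncc1Br | intermediate
4 | 2-(3-bromo-5-methylpyridin-4-yl)ethan-1-ol | OCCc1c(C)cncc1Br | intermediate
5 | carbon monoxide | [C-]#[O+] | starting material
6 | 5-methyl-3,4-dihydro-1H-pyrano[3,4-c]pyridin-1-one | O=C1OCCc2c1cncc2C | intermediate
7 | iodomethane | CI | starting material
8 | 5,7-dimethyl-1-oxo-3,4-dihydro-1H-pyrano[3,4-c]pyridin-7-ium iodide | O=C1OCCc2c1c[n+](C)cc2C.[I-] | intermediate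
9 | rac-(4aS,5R,8aS)-5,7-dimethyloctahydro-1H-pyrano[3,4-c]pyridin-1-one, all-cis, both enantiomers | O=C1OCC[C@@H]2[C@H]1CN(C)C[C@@H]2C.O=C1OCC[C@H]2[C@@H]1CN(C)C[C@H]2C | intermediate
10 | O,O'-di-p-toluoyltartaric acid, one enantiomer (tartrate stereocentres left unspecified in the SMILES of 10 and 11) | OC(=O)C(OC(=O)c1ccc(C)cc1)C(OC(=O)c1ccc(C)cc1)C(=O)O | starting material
11 | 1:1 salt of the (4aS,5R,8aS)-lactone (N-protonated) with hydrogen di-p-toluoyltartrate | O=C1OCC[C@@H]2[C@H]1C[NH+](C)C[C@@H]2C.OC(=O)C(OC(=O)c1ccc(C)cc1)C(OC(=O)c1ccc(C)cc1)C(=O)[O-] | intermediate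
12 | (4aS,5R,8aS)-5,7-dimethyloctahydro-1H-pyrano[3,4-c]pyridin-1-one | O=C1OCC[C@@H]2[C@H]1CN(C)C[C@@H]2C | intermediate
13 | (4aS,5R,8aS)-5,7-dimethyloctahydro-1H-pyrano[3,4-c]pyridin-1-ol (lactol, C1 anomers) | OC1OCC[C@@H]2[C@H]1CN(C)C[C@@H]2C | intermediate
14 | methyltriphenylphosphonium bromide | C[P+](c1ccccc1)(c1ccccc1)c1ccccc1.[Br-] | starting material
15 | methylidenetriphenylphosphorane | C=P(c1ccccc1)(c1ccccc1)c1ccccc1 | intermediate
16 | 2-[(3S,4S,5R)-3-ethenyl-1,5-dimethylpiperidin-4-yl]ethan-1-ol (all-cis) | OCC[C@@H]1[C@@H](CN(C)C[C@@H]1C)C=C | intermediate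
17 | 2-[(3S,4S,5R)-3-ethenyl-1,5-dimethylpiperidin-4-yl]acetaldehyde (all-cis) | O=CC[C@@H]1[C@@H](CN(C)C[C@@H]1C)C=C | intermediate
18 | diiodosamarium(III) ketyl of 17 (radical on the former aldehyde carbon) | I[Sm](I)O[CH]C[C@@H]1[C@@H](CN(C)C[C@@H]1C)C=C | intermediate
19 | cyclised samarium alkoxide with a primary radical on the C7 CH2 group | I[Sm](I)O[C@H]1C[C@@H]2[C@@H](CN(C)C[C@@H]2C)[C@@H]1[CH2] | intermediate
20 | cyclised samarium alkoxide with a C7–CH2–SmI2 group | I[Sm](I)O[C@H]1C[C@@H]2[C@@H](CN(C)C[C@@H]2C)[C@@H]1C[Sm](I)I | intermediate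
21 | (4R,4aS,6S,7S,7aR)-2,4,7-trimethyloctahydro-1H-cyclopenta[c]pyridin-6-ol (OH concave, trans to 7-methyl) | O[C@H]1C[C@@H]2[C@@H](CN(C)C[C@@H]2C)[C@@H]1C | intermediate
22 | geranyl acetate, (2E)-3,7-dimethylocta-2,6-dien-1-yl acetate | CC(C)=CCC/C(C)=C/COC(C)=O | starting material
23 | (2E,6E)-8-hydroxy-3,7-dimethylocta-2,6-dien-1-yl acetate | OC/C(C)=C/CC/C(C)=C/COC(C)=O | intermediate
24 | (2E,6E)-2,6-dimethylocta-2,6-diene-1,8-diol | OC/C(C)=C/CC/C(C)=C/CO | intermediate
25 | (2E,6E)-2,6-dimethylocta-2,6-dienedial | O=C/C(C)=C/CC/C(C)=C/C=O | intermediate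
26 | (2E,6E)-2,6-dimethylocta-2,6-dienedioic acid | OC(=O)/C(C)=C/CC/C(C)=C/C(=O)O | intermediate
27 | monoester of 26 at C8 (3-methyl-enoate end) with the (6R)-amino alcohol unit, C1 acid free | C/C(=C\C(=O)O[C@@H]1C[C@@H]2[C@@H](CN(C)C[C@@H]2C)[C@@H]1C)CC/C=C(\C)C(=O)O | intermediate
28 | monoester of 26 at C1 (2-methyl-enoate end) with the (6R)-amino alcohol unit, C8 acid free | C/C(=C\C(=O)O)CC/C=C(\C)C(=O)O[C@@H]1C[C@@H]2[C@@H](CN(C)C[C@@H]2C)[C@@H]1C | intermediate
29 | bis[(4R,4aS,6R,7S,7aR)-2,4,7-trimethyloctahydro-1H-cyclopenta[c]pyridin-6-yl] (2E,6E)-2,6-dimethylocta-2,6-dienedioate | C/C(=C\C(=O)O[C@@H]1C[C@@H]2[C@@H](CN(C)C[C@@H]2C)[C@@H]1C)CC/C=C(\C)C(=O)O[C@@H]1C[C@@H]2[C@@H](CN(C)C[C@@H]2C)[C@@H]1C | target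

Total step count: 14. Longest linear sequence: 10 (steps 1–9 and 14).

Steps most likely to fail

1. Step 9. The ketyl may be reduced on to the primary alcohol or dimerise to a pinacol faster than it adds to the unactivated vinyl group. The bulky samarium alkoxide, which has to lie on the concave face, may also erode the anti preference at C6. The fallback sets out from 17. It forms the same C6–C7 bond by a titanocene-catalysed reductive cyclisation of the enal with a hydrosilane (Cp2Ti(PMe3)2 cat., Ph2SiH2, toluene). A cis-fused oxatitanacyclopentane built on the convex face holds oxygen and CH2 on the same side. After σ-bond metathesis with the silane it should give (4R,4aS,6R,7S,7aR)-6-(diphenylsilyloxy)-2,4,7-trimethyloctahydro-1H-cyclopenta[c]pyridine F1. Mild acid hydrolysis frees (4R,4aS,6R,7S,7aR)-2,4,7-trimethyloctahydro-1H-cyclopenta[c]pyridin-6-ol F2, which already has the C6 configuration of the target. F2 is joined to 26 with retention by a twofold Steglich esterification (EDC, DMAP, CH2Cl2), and the fallback comes back to the route at 29.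

2. Step 4. Partly reduced enamine and iminium intermediates may leave the catalyst surface, tautomerise and be reduced from either face, which would erode the all-cis selectivity. The reduction may also stall at the vinylogous carbamate stage. The fallback sets out from 8 and splits the reduction into two stages. NaBH4 in MeOH at 0 °C should give the 1,2,5,6-tetrahydropyridine, rac-5,7-dimethyl-3,4,5,6,7,8-hexahydro-1H-pyrano[3,4-c]pyridin-1-one F3, in which only the tetrasubstituted C4a=C8a enoate double bond remains. Allylic strain against C4 pushes the C5 methyl group into a pseudoaxial position, where it blocks one face. Hydrogenation under pressure (Rh/Al2O3 or PtO2, EtOH) should therefore add both hydrogen atoms anti to it, and the fallback comes back to the route at 9.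

3. Step 14. The activated alcohol may undergo β-elimination to the cyclopentene, the reaction may stall at the monoester stage, or acyl transfer with retention may compete with SN2 displacement. The fallback sets out from 21 and separates activation from displacement. MsCl and Et3N in CH2Cl2 at 0 °C give (4R,4aS,6S,7S,7aR)-2,4,7-trimethyloctahydro-1H-cyclopenta[c]pyridin-6-yl methanesulfonate F4. The dicaesium salt of 26 (Cs2CO3, DMF, 60 °C) displaces the mesylate with inversion at both C6 centres, and the fallback comes back to the route at 29.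

Further compounds
F1 | step 9 | (4R,4aS,6R,7S,7aR)-6-(diphenylsilyloxy)-2,4,7-trimethyloctahydro-1H-cyclopenta[c]pyridine | [SiH](c1ccccc1)(c1ccccc1)O[C@@H]1C[C@@H]2[C@@H](CN(C)C[C@@H]2C)[C@@H]1C
F2 | step 9 | (4R,4aS,6R,7S,7aR)-2,4,7-trimethyloctahydro-1H-cyclopenta[c]pyridin-6-ol | O[C@@H]1C[C@@H]2[C@@H](CN(C)C[C@@H]2C)[C@@H]1C
F3 | step 4 | rac-5,7-dimethyl-3,4,5,6,7,8-hexahydro-1H-pyrano[3,4-c]pyridin-1-one (both enantiomers) | O=C1OCCC2=C1CN(C)C[C@@H]2C.O=C1OCCC2=C1CN(C)C[C@H]2C
F4 | step 14 | (4R,4aS,6S,7S,7aR)-2,4,7-trimethyloctahydro-1H-cyclopenta[c]pyridin-6-yl methanesulfonate | CS(=O)(=O)O[C@H]1C[C@@H]2[C@@H](CN(C)C[C@@H]2C)[C@@H]1C
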